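**Plan**

- Retrosynthesis: the last cut is the C10–C11 single bond (carotenoid numbering, primed for the ε half). It lies between the preformed E olefins C9=C10 and C11=C12 and carries no stereocentre, so a C14 β-end dienyl iodide and a C26 ε-end heptaenyl boronate, each already carrying its palmitate, can be joined by alkenyl–alkenyl cross-coupling.
- Further cuts: the C26 half at C11–C12 (one-carbon boryl olefination of a C25 aldehyde) and at C11'=C12' (Wittig, C15 + C10); the C14 half at C10–I and C9–CH3 (carboalumination–iodination of an enyne) and at C6–C7 (Heck on the β-ring enol triflate).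
- Forward: β-ring: ketoisophorone → actinol → enol triflate → 3-silyloxy-β-ionone → enyne → dienyl iodide → palmitate. ε-ring: (R)-α-ionone → 3-hydroxy-α-ionone → C15 phosphonium salt → C25 aldehyde → C26 boronate. The two halves are joined last; both six-membered rings come from the starting materials.
- Stereochemistry: C3 (R) from enzymatic reduction of ketoisophorone; C6' (R) from (R)-α-ionone; C3' (R) from enzymatic trans-selective allylic hydroxylation. All chain olefins are E, from Heck coupling, syn-carboalumination, Wittig with equilibration, chromium-mediated olefination and a stereoretentive coupling.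

Key step: step 15

Remark: (R)-α-ionone of high enantiomeric purity and (2E,4E,6E)-2,7-dimethylocta-2,4,6-trienedial are taken as purchasable.

**Route**

Step 1
Reactants: 1 ketoisophorone (2,6,6-trimethylcyclohex-2-ene-1,4-dione)
Product: 3 (4R,6R)-4-hydroxy-2,2,6-trimethylcyclohexanone (actinol), via (6R)-levodione 2 (not isolated)
Conditions: ene-reductase of the old yellow enzyme family, NADPH cat., D-glucose, glucose dehydrogenase, phosphate buffer pH 7, 30 °C; then levodione reductase (short-chain carbonyl reductase, NADH), same pot, 30 °C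
Reagents that add atoms: none
Why: Biocatalytic asymmetric reduction, in which the ene-reductase should saturate the C2=C3 bond to set the methyl-bearing centre as 6R and the carbonyl reductase should then reduce only the unhindered C4 ketone from one face to the 4R alcohol, so both centres are enzyme-controlled.

Step 2
Reactants: 3 (4R,6R)-actinol
Product: 4 (4R,6R)-4-(tert-butyldimethylsilyloxy)-2,2,6-trimethylcyclohexanone
Conditions: TBSCl, imidazole, DMF, 23 °C
Reagents that add atoms: tert-butyldimethylsilyl chloride (TBSCl), CC(C)(C)[Si](C)(C)Cl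
Why: Standard silylation of an unhindered secondary alcohol, needed because the next four steps use strong bases and AlMe3.

Step 3
Reactants: 4 silyl ether ketone
Product: 6 (R)-4-(tert-butyldimethylsilyloxy)-2,6,6-trimethylcyclohex-1-en-1-yl trifluoromethanesulfonate, via lithium enolate 5 (not isolated)
Conditions: LiN(iPr)2, THF, −78 → 0 °C; then PhNTf2, −78 → 23 °C; aqueous work-up
Reagents that add atoms: N-phenylbis(trifluoromethanesulfonimide) (PhNTf2), O=S(=O)(N(c1ccccc1)S(=O)(=O)C(F)(F)F)C(F)(F)F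
Why: Only C6 carries an α-hydrogen, so enolisation is regiodefined and O-triflation of the enolate should give the tetrasubstituted enol triflate; the C6 centre is given up and the silyloxy centre is untouched.

Step 4
Reactants: 6 enol triflate; 7 methyl vinyl ketone
Product: 8 (3R)-3-(tert-butyldimethylsilyloxy)-β-ionone [(E)-4-[(4R)-4-(tert-butyldimethylsilyloxy)-2,6,6-trimethylcyclohex-1-en-1-yl]but-3-en-2-one]
Conditions: Pd(OAc)2 (5 mol %), PPh3 (10 mol %), Et3N, DMF, 70 °C
Reagents that add atoms: none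
Why: Heck–Mizoroki coupling of an enol triflate with an enone, in which syn-insertion and syn-β-hydride elimination should give the E enone and so form the C6–C7 bond and the C7=C8 olefin in one step.

Step 5
Reactants: 8 silyloxy-β-ionone
Product: 11 tert-butyl{[(1R)-4-[(E)-but-1-en-3-yn-1-yl]-3,5,5-trimethylcyclohex-3-en-1-yl]oxy}dimethylsilane, via lithium dienolate 9 (not isolated), via enol diethyl phosphate 10 (not isolated)
Conditions: LiN(iPr)2 (1.05 equiv), THF, −78 °C; ClP(O)(OEt)2, −78 → 23 °C; then LiN(iPr)2 (2.3 equiv), −78 → 23 °C; H2O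
Reagents that add atoms: none
Why: Methyl ketone to terminal alkyne conversion by way of the kinetic enol phosphate and base-induced elimination, a sequence established for β-ionone itself and tolerant of the silyl ether.

Step 6
Reactants: 11 enyne
Product: 13 tert-butyl{[(1R)-4-[(1E,3E)-4-iodo-3-methylbuta-1,3-dien-1-yl]-3,5,5-trimethylcyclohex-3-en-1-yl]oxy}dimethylsilane, via dimethylalkenylalane 12 (not isolated)
Conditions: AlMe3 (2 equiv), Cp2ZrCl2 (0.3 equiv), ClCH2CH2Cl, 23 °C; then I2, THF, −30 → 0 °C, dark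
Reagents that add atoms: trimethylaluminium (AlMe3), C[Al](C)C; iodine (I2), II
Why: Negishi zirconium-catalysed carboalumination should add methyl and aluminium syn across the terminal alkyne with aluminium at the terminal carbon, and iodinolysis with retention should then give the (E)-C9=C10 iodide with the C19 methyl in place.

Step 7
Reactants: 13 silyl-protected dienyl iodide
Product: 14 (1R)-4-[(1E,3E)-4-iodo-3-methylbuta-1,3-dien-1-yl]-3,5,5-trimethylcyclohex-3-en-1-ol
Conditions: Bu4NF, THF, 0 → 23 °C, dark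
Reagents that add atoms: none
Why: Fluoride desilylation, to which alkenyl iodides and the triene are inert.

Step 8
Reactants: 14 hydroxy dienyl iodide; 15 palmitoyl chloride (hexadecanoyl chloride)
Product: 16 (1R)-4-[(1E,3E)-4-iodo-3-methylbuta-1,3-dien-1-yl]-3,5,5-trimethylcyclohex-3-en-1-yl hexadecanoate (β-end C14 iodide)
Conditions: pyridine, DMAP cat., CH2Cl2, 0 → 23 °C, dark
Reagents that add atoms: none
Why: Nucleophile-catalysed acylation of a secondary alcohol with an acid chloride, with no change at the carbinol centre.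

Step 9
Reactants: 17 (R)-α-ionone [(E)-4-[(1R)-2,6,6-trimethylcyclohex-2-en-1-yl]but-3-en-2-one]
Product: 18 (3R,6R)-3-hydroxy-α-ionone [(E)-4-[(1R,4R)-4-hydroxy-2,6,6-trimethylcyclohex-2-en-1-yl]but-3-en-2-one]
Conditions: engineered cytochrome P450 BM3 (CYP102A1) monooxygenase variant, O2 (air), NADPH cat., D-glucose, glucose dehydrogenase, phosphate buffer pH 7.5, 2 % DMSO, 25 °C
Reagents that add atoms: dioxygen (O2), O=O
Why: Enzymatic allylic C–H hydroxylation (hydrogen abstraction and oxygen rebound) of α-ionone, known to occur at the ring allylic CH2 (C3) on the face opposite the C6 side chain, so the new C3 centre should be set trans to C6 by the active site together with the existing centre.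

Step 10
Reactants: 18 (3R,6R)-3-hydroxy-α-ionone
Product: 19 (1R,4R)-4-[(1E)-3-hydroxy-3-methylpenta-1,4-dien-1-yl]-3,5,5-trimethylcyclohex-2-en-1-ol (epimers at the tertiary carbinol)
Conditions: CH2=CHMgBr (3 equiv), THF, −30 → 0 °C; then H2O
Reagents that add atoms: vinylmagnesium bromide, C=C[Mg]Br
Why: Grignard 1,2-addition to the ionone carbonyl after deprotonation of the free hydroxyl; the new tertiary carbinol centre is formed unselectively and is erased in step 12.

Step 11
Reactants: 19 diol; 15 palmitoyl chloride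
Product: 20 (1R,4R)-4-[(1E)-3-hydroxy-3-methylpenta-1,4-dien-1-yl]-3,5,5-trimethylcyclohex-2-en-1-yl hexadecanoate
Conditions: pyridine, DMAP cat., CH2Cl2, −10 → 0 °C
Reagents that add atoms: none
Why: Chemoselective acylation, because the secondary ring alcohol should react far faster than the hindered tertiary carbinol; the ester also protects the allylic C3' oxygen against ionisation in the next step.

Step 12
Reactants: 20 tertiary allylic alcohol
Product: 21 [(2E,4E)-3-methyl-5-[(1R,4R)-2,6,6-trimethyl-4-(hexadecanoyloxy)cyclohex-2-en-1-yl]penta-2,4-dien-1-yl]triphenylphosphonium bromide (ε-end C15 salt)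
Conditions: PPh3·HBr (1.05 equiv), CH2Cl2/MeOH, 0 → 23 °C; trituration with hexane/ethyl acetate
Reagents that add atoms: triphenylphosphine hydrobromide (PPh3·HBr), [Br-].c1ccc(cc1)[PH+](c1ccccc1)c1ccccc1
Why: Acid-mediated allylic transposition (SN1') in which the doubly allylic tertiary alcohol ionises to a pentadienyl cation that PPh3 captures at the primary terminus, the classical vinyl carbinol to C15 phosphonium salt conversion, expected to give mainly the 9'E salt.

Step 13
Reactants: 21 ε-end C15 phosphonium bromide; 22 (2E,4E,6E)-2,7-dimethylocta-2,4,6-trienedial (3 equiv)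
Product: 24 (2E,4E,6E,8E,10E,12E)-2,7,11-trimethyl-13-[(1R,4R)-2,6,6-trimethyl-4-(hexadecanoyloxy)cyclohex-2-en-1-yl]trideca-2,4,6,8,10,12-hexaenal (C25 aldehyde), via phosphonium ylide 23 (not isolated)
Conditions: 1,2-epoxybutane, 65 °C, Ar, dark; then heptane, 90 °C (equilibration of the new olefin to E)
Reagents that add atoms: none
Why: Wittig olefination under the non-nucleophilic epoxide conditions that spare the ester, with the dialdehyde in excess so that only one formyl group reacts (the C25 product is the less electrophilic aldehyde); the C11'=C12' olefin is brought to E by thermal equilibration.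

Step 14
Reactants: 24 C25 aldehyde
Product: 25 2-[(1E,3E,5E,7E,9E,11E,13E)-3,8,12-trimethyl-14-[(1R,4R)-2,6,6-trimethyl-4-(hexadecanoyloxy)cyclohex-2-en-1-yl]tetradeca-1,3,5,7,9,11,13-heptaen-1-yl]-4,4,5,5-tetramethyl-1,3,2-dioxaborolane (ε-end C26 boronate)
Conditions: Cl2CHBpin (2 equiv), CrCl2 (8 equiv), LiI (4 equiv), THF, 23 °C, dark; chromatography on deactivated silica
Reagents that add atoms: 2-(dichloromethyl)-4,4,5,5-tetramethyl-1,3,2-dioxaborolane (Cl2CHBpin), ClC(Cl)B1OC(C)(C)C(C)(C)O1
Why: Takai-type olefination with a geminal dichromium boryl reagent, which should add to the aldehyde and eliminate anti to give the (E)-alkenyl boronate, installing C11 with its boron handle in one step under conditions that tolerate esters.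

Step 15
Reactants: 16 β-end C14 dienyl iodide palmitate; 25 ε-end C26 heptaenyl boronate palmitate
Product: 26 helenien [(3R,3'R,6'R)-β,ε-carotene-3,3'-diyl dihexadecanoate]
Conditions: Pd(OAc)2 (5 mol %), SPhos (2-dicyclohexylphosphino-2',6'-dimethoxybiphenyl, 10 mol %), aqueous K3PO4 (3 equiv), THF, 30 °C, Ar, dark
Reagents that add atoms: none
Why: Zerovalent palladium formed in situ should insert into the C10–I bond of 16 with retention, the phosphate-activated boronate of 25 should transfer its C11 alkenyl group with retention, and reductive elimination should forge the C10–C11 sp2–sp2 bond, completing the conjugated decaene and the whole skeleton with both esters in place. The closest known reaction type is the Suzuki–Miyaura alkenyl–alkenyl coupling used to assemble retinoid and carotenoid polyenes. No ring is closed and no stereocentre is formed; C3, C3' and C6' are spectators, and the E geometry at C9=C10 and C11=C12 is carried over from the two partners. The step needs chemoselectivity for C–I insertion over ionisation of the allylic C3' palmitate to a π-allyl complex, and it must spare both esters and the base-sensitive C6' allylic centre; the much faster oxidative addition of the alkenyl iodide with an electron-rich biaryl phosphine near ambient temperature and the mild phosphate base should secure this. Exclusion of light and oxygen limits E/Z isomerisation and oxidative loss of the polyene.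

**Compound list**

1 | ketoisophorone (2,6,6-trimethylcyclohex-2-ene-1,4-dione) | CC1=CC(=O)CC(C)(C)C1=O | starting material
2 | (6R)-levodione [(R)-2,2,6-trimethylcyclohexane-1,4-dione] | O=C1C[C@@H](C)C(=O)C(C)(C)C1 | intermediate
3 | (4R,6R)-4-hydroxy-2,2,6-trimethylcyclohexanone (actinol) | O[C@@H]1C[C@@H](C)C(=O)C(C)(C)C1 | intermediate
4 | (4R,6R)-4-(tert-butyldimethylsilyloxy)-2,2,6-trimethylcyclohexanone | CC(C)(C)[Si](C)(C)O[C@@H]1C[C@@H](C)C(=O)C(C)(C)C1 | intermediate
5 | lithium (R)-4-(tert-butyldimethylsilyloxy)-2,6,6-trimethylcyclohex-1-en-1-olate | CC(C)(C)[Si](C)(C)O[C@@H]1CC(C)=C(O[Li])C(C)(C)C1 | intermediate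
6 | (R)-4-(tert-butyldimethylsilyloxy)-2,6,6-trimethylcyclohex-1-en-1-yl trifluoromethanesulfonate | CC(C)(C)[Si](C)(C)O[C@@H]1CC(C)=C(OS(=O)(=O)C(F)(F)F)C(C)(C)C1 | intermediate
7 | methyl vinyl ketone | CC(=O)C=C | starting material
8 | (3R)-3-(tert-butyldimethylsilyloxy)-β-ionone | CC(C)(C)[Si](C)(C)O[C@@H]1CC(C)=C(/C=C/C(C)=O)C(C)(C)C1 | intermediate
9 | lithium dienolate of 8 (methyl-side enolate) | CC(C)(C)[Si](C)(C)O[C@@H]1CC(C)=C(/C=C/C(=C)O[Li])C(C)(C)C1 | intermediate
10 | diethyl (E)-4-[(4R)-4-(tert-butyldimethylsilyloxy)-2,6,6-trimethylcyclohex-1-en-1-yl]buta-1,3-dien-2-yl phosphate | CC(C)(C)[Si](C)(C)O[C@@H]1CC(C)=C(/C=C/C(=C)OP(=O)(OCC)OCC)C(C)(C)C1 | intermediate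
11 | tert-butyl{[(1R)-4-[(E)-but-1-en-3-yn-1-yl]-3,5,5-trimethylcyclohex-3-en-1-yl]oxy}dimethylsilane | CC(C)(C)[Si](C)(C)O[C@@H]1CC(C)=C(/C=C/C#C)C(C)(C)C1 | intermediate
12 | dimethyl[(1E,3E)-2-methyl-4-[(4R)-4-(tert-butyldimethylsilyloxy)-2,6,6-trimethylcyclohex-1-en-1-yl]buta-1,3-dien-1-yl]alane | CC(C)(C)[Si](C)(C)O[C@@H]1CC(C)=C(/C=C/C(C)=C/[Al](C)C)C(C)(C)C1 | intermediate
13 | tert-butyl{[(1R)-4-[(1E,3E)-4-iodo-3-methylbuta-1,3-dien-1-yl]-3,5,5-trimethylcyclohex-3-en-1-yl]oxy}dimethylsilane | CC(C)(C)[Si](C)(C)O[C@@H]1CC(C)=C(/C=C/C(C)=C/I)C(C)(C)C1 | intermediate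
14 | (1R)-4-[(1E,3E)-4-iodo-3-methylbuta-1,3-dien-1-yl]-3,5,5-trimethylcyclohex-3-en-1-ol | O[C@@H]1CC(C)=C(/C=C/C(C)=C/I)C(C)(C)C1 | intermediate
15 | palmitoyl chloride (hexadecanoyl chloride) | CCCCCCCCCCCCCCCC(=O)Cl | starting material
16 | (1R)-4-[(1E,3E)-4-iodo-3-methylbuta-1,3-dien-1-yl]-3,5,5-trimethylcyclohex-3-en-1-yl hexadecanoate | CCCCCCCCCCCCCCCC(=O)O[C@@H]1CC(C)=C(/C=C/C(C)=C/I)C(C)(C)C1 | intermediate
17 | (R)-α-ionone | CC(=O)/C=C/[C@H]1C(C)=CCCC1(C)C | starting material
18 | (3R,6R)-3-hydroxy-α-ionone | CC(=O)/C=C/[C@H]1C(C)=C[C@H](O)CC1(C)C | intermediate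
19 | (1R,4R)-4-[(1E)-3-hydroxy-3-methylpenta-1,4-dien-1-yl]-3,5,5-trimethylcyclohex-2-en-1-ol (carbinol epimers) | C=CC(C)(O)/C=C/[C@H]1C(C)=C[C@H](O)CC1(C)C | intermediate
20 | (1R,4R)-4-[(1E)-3-hydroxy-3-methylpenta-1,4-dien-1-yl]-3,5,5-trimethylcyclohex-2-en-1-yl hexadecanoate | C=CC(C)(O)/C=C/[C@H]1C(C)=C[C@H](OC(=O)CCCCCCCCCCCCCCC)CC1(C)C | intermediate
21 | [(2E,4E)-3-methyl-5-[(1R,4R)-2,6,6-trimethyl-4-(hexadecanoyloxy)cyclohex-2-en-1-yl]penta-2,4-dien-1-yl]triphenylphosphonium bromide | [Br-].c1ccccc1[P+](c1ccccc1)(c1ccccc1)C/C=C(C)/C=C/[C@H]2C(C)=C[C@H](OC(=O)CCCCCCCCCCCCCCC)CC2(C)C | intermediate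
22 | (2E,4E,6E)-2,7-dimethylocta-2,4,6-trienedial | O=C/C(C)=C/C=C/C=C(C)/C=O | starting material
23 | phosphonium ylide of 21 | c1ccccc1[P+](c1ccccc1)(c1ccccc1)[CH-]/C=C(C)/C=C/[C@H]2C(C)=C[C@H](OC(=O)CCCCCCCCCCCCCCC)CC2(C)C | intermediate
24 | (2E,4E,6E,8E,10E,12E)-2,7,11-trimethyl-13-[(1R,4R)-2,6,6-trimethyl-4-(hexadecanoyloxy)cyclohex-2-en-1-yl]trideca-2,4,6,8,10,12-hexaenal | O=C/C(C)=C/C=C/C=C(C)/C=C/C=C(C)/C=C/[C@H]1C(C)=C[C@H](OC(=O)CCCCCCCCCCCCCCC)CC1(C)C | intermediate
25 | 2-[(1E,3E,5E,7E,9E,11E,13E)-3,8,12-trimethyl-14-[(1R,4R)-2,6,6-trimethyl-4-(hexadecanoyloxy)cyclohex-2-en-1-yl]tetradeca-1,3,5,7,9,11,13-heptaen-1-yl]-4,4,5,5-tetramethyl-1,3,2-dioxaborolane | CC1(C)OB(/C=C/C(C)=C/C=C/C=C(C)/C=C/C=C(C)/C=C/[C@H]2C(C)=C[C@H](OC(=O)CCCCCCCCCCCCCCC)CC2(C)C)OC1(C)C | intermediate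
26 | helenien [(3R,3'R,6'R)-β,ε-carotene-3,3'-diyl dihexadecanoate] | CCCCCCCCCCCCCCCC(=O)O[C@@H]1CC(C)=C(/C=C/C(C)=C/C=C/C(C)=C/C=C/C=C(C)/C=C/C=C(C)/C=C/[C@H]2C(C)=C[C@H](OC(=O)CCCCCCCCCCCCCCC)CC2(C)C)C(C)(C)C1 | target

**Summary**

Total step count: 15. Longest linear sequence: 9 steps (steps 1–8, then step 15).

**Steps most likely to fail**

Step 15. The heptaenyl boronate may lose boron by protodeboronation or homocouple faster than it transmetalates, zerovalent palladium may ionise the allylic C3' ester, and the polyene may isomerise. The fallback gives up the C10–C11 coupling for a Wittig olefination at C11=C12. It sets out from 8 and 24 and comes back at 26. Silyl ether 8 is cleaved with Bu4NF to (3R)-3-hydroxy-β-ionone F1. CH2=CHMgBr (excess, THF) adds to the ketone to give the vinyl carbinol diol F2. Selective acylation with 15 (pyridine, DMAP) gives the ring palmitate F3. PPh3·HBr converts this into the β-end C15 phosphonium bromide F4. Wittig condensation of F4 with aldehyde 24 (1,2-epoxybutane, 65 °C, then thermal equilibration in heptane) should give 26.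

Step 14. The geminal dichromium reagent may add only sluggishly to the poorly electrophilic hexaenal, reductive pinacol-type coupling of the aldehyde may compete, and the product may lose boron on silica. The fallback installs C11 as an alkyne carbon and then hydroborates. It sets out from 24 and comes back at 25. Colvin homologation of 24 (Me3SiCHN2 lithiated with LiN(iPr)2, THF, −78 → 0 °C) should give the terminal polyenyne F5. Hydroboration of the alkyne with pinacolborane under Cp2Zr(H)Cl catalysis (syn, anti-Markovnikov) should give 25.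

Step 9. The enzymatic hydroxylation may stall at low conversion, over-oxidise the alcohol to the 3-ketone, or lose regio- or facial selectivity. The fallback is a chemical oxidation, reduction and inversion sequence in which both C3 epimers converge. It sets out from 17 and comes back at 20.
- Ketalisation of 17 (ethylene glycol, HC(OMe)3, pyridinium p-toluenesulfonate) gives the (R)-α-ionone dioxolane F6.
- Allylic oxidation (CrO3, 3,5-dimethylpyrazole, CH2Cl2, −20 °C) gives the 3-oxo dioxolane F7.
- Luche reduction (NaBH4, CeCl3·7H2O, MeOH) gives the trans (3R,6R) alcohol F8 and the cis (3S,6R) alcohol F9, which are separated.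
- F8 is acylated with 15 (pyridine, DMAP), and F9 undergoes Mitsunobu esterification with palmitic acid (PPh3, DIAD) with inversion; both give the same (3R,6R) palmitate dioxolane F10.
- Mild hydrolysis of the ketal (pyridinium p-toluenesulfonate, wet acetone) gives (3R,6R)-3-(hexadecanoyloxy)-α-ionone F11.
- Addition of CH2=CHMgBr (1.1 equiv, THF, −78 °C) to the ketone should give 20.

**Further compounds**

F1 | step 15 | (3R)-3-hydroxy-β-ionone | O[C@@H]1CC(C)=C(/C=C/C(C)=O)C(C)(C)C1
F2 | step 15 | (1R)-4-[(1E)-3-hydroxy-3-methylpenta-1,4-dien-1-yl]-3,5,5-trimethylcyclohex-3-en-1-ol (carbinol epimers) | O[C@@H]1CC(C)=C(/C=C/C(C)(O)C=C)C(C)(C)C1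
F3 | step 15 | (1R)-4-[(1E)-3-hydroxy-3-methylpenta-1,4-dien-1-yl]-3,5,5-trimethylcyclohex-3-en-1-yl hexadecanoate | CCCCCCCCCCCCCCCC(=O)O[C@@H]1CC(C)=C(/C=C/C(C)(O)C=C)C(C)(C)C1
F4 | step 15 | [(2E,4E)-3-methyl-5-[(4R)-2,6,6-trimethyl-4-(hexadecanoyloxy)cyclohex-1-en-1-yl]penta-2,4-dien-1-yl]triphenylphosphonium bromide | [Br-].CCCCCCCCCCCCCCCC(=O)O[C@@H]1CC(C)=C(/C=C/C(C)=C/C[P+](c2ccccc2)(c2ccccc2)c2ccccc2)C(C)(C)C1
F5 | step 14 | (1R,4R)-3,5,5-trimethyl-4-[(1E,3E,5E,7E,9E,11E)-3,7,12-trimethyltetradeca-1,3,5,7,9,11-hexaen-13-yn-1-yl]cyclohex-2-en-1-yl hexadecanoate | C#C/C(C)=C/C=C/C=C(C)/C=C/C=C(C)/C=C/[C@H]1C(C)=C[C@H](OC(=O)CCCCCCCCCCCCCCC)CC1(C)C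
F6 | step 9 | 2-methyl-2-[(E)-2-[(1R)-2,6,6-trimethylcyclohex-2-en-1-yl]ethenyl]-1,3-dioxolane | CC1(/C=C/[C@H]2C(C)=CCCC2(C)C)OCCO1
F7 | step 9 | (4R)-3,5,5-trimethyl-4-[(E)-2-(2-methyl-1,3-dioxolan-2-yl)ethenyl]cyclohex-2-en-1-one | CC1(/C=C/[C@H]2C(C)=CC(=O)CC2(C)C)OCCO1
F8 | step 9 | (1R,4R)-3,5,5-trimethyl-4-[(E)-2-(2-methyl-1,3-dioxolan-2-yl)ethenyl]cyclohex-2-en-1-ol (trans) | CC1(/C=C/[C@H]2C(C)=C[C@H](O)CC2(C)C)OCCO1
F9 | step 9 | (1S,4R)-3,5,5-trimethyl-4-[(E)-2-(2-methyl-1,3-dioxolan-2-yl)ethenyl]cyclohex-2-en-1-ol (cis) | CC1(/C=C/[C@H]2C(C)=C[C@@H](O)CC2(C)C)OCCO1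
F10 | step 9 | (1R,4R)-3,5,5-trimethyl-4-[(E)-2-(2-methyl-1,3-dioxolan-2-yl)ethenyl]cyclohex-2-en-1-yl hexadecanoate | CC1(/C=C/[C@H]2C(C)=C[C@H](OC(=O)CCCCCCCCCCCCCCC)CC2(C)C)OCCO1
F11 | step 9 | (3R,6R)-3-(hexadecanoyloxy)-α-ionone | CC(=O)/C=C/[C@H]1C(C)=C[C@H](OC(=O)CCCCCCCCCCCCCCC)CC1(C)C
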